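**Retrosynthetic overview**
1. The target is the unsymmetrical 6,6'-dimer of teracacidin (2R,3R,4R, all-cis) and isoteracacidin (2R,3R,4S). The halves differ only at the acid-labile benzylic C4. Both are therefore taken from one C2-symmetric precursor, C4 is sorted last by SN1 equilibration (the mixed isomer has a statistical weight of two), and six benzyl ethers are then removed.
2. Both 2,3-cis-3,4-diols come from a (2S,2'S)-bis(flav-3-ene): bromohydrin on the face anti to the aryl group, closure to the epoxide syn to it, opening at C4.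
3. Key disconnection: both O1–C2 bonds at once. A double enantioselective dehydrative cyclisation of a bis(1,3-diarylallyl alcohol) under a chiral Brønsted acid forms rings C and C' and both C2 centres in one operation.
4. The bis(allylic alcohol) comes from a bis(2'-hydroxychalcone), made by double Claisen–Schmidt condensation of a 5,5'-biaryl bis(acetophenone). The biaryl comes from para–para oxidative coupling of gallacetophenone 3,4-dibenzyl ether.
5. Ring order: rings A, A', B and B' are bought, the biaryl bond is made first, and rings C and C' form together in step 4. The oxiranes of step 5 are transient.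

Assumption: the 6,6'-axis has only two ortho oxygen substituents, rotates freely and carries no descriptor; the acid of step 4 is defined as the enantiomer that gives the 2S centres.

**Step 1**
Reactants: 1 1-(2,3,4-trihydroxyphenyl)ethanone (gallacetophenone)
Product: 2 1-[3,4-bis(benzyloxy)-2-hydroxyphenyl]ethanone
Conditions: BnBr (2.05 equiv), K2CO3 (2.2 equiv), DMF, rt to 40 °C
Reagents that add atoms: benzyl bromide, BrCc1ccccc1
Why: Williamson etherification in which the 2-OH, locked in a hydrogen bond to the acetyl group, is the least nucleophilic oxygen, so two equivalents of halide alkylate only O3 and O4.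

**Step 2**
Reactants: 2 1-[3,4-bis(benzyloxy)-2-hydroxyphenyl]ethanone (two molecules)
Product: 3 1,1'-[2,2',3,3'-tetrakis(benzyloxy)-4,4'-dihydroxybiphenyl-5,5'-diyl]diethanone
Conditions: K2S2O8 (0.6 equiv), FeSO4·7H2O (10 mol %), MeCN–H2O 2:1, 75 °C
Reagents that add atoms: none
Why: Oxidative phenol coupling (the iron/persulfate type used to dimerise acyl guaiacols) in which both ortho positions of the phenoxyl radical are blocked by acetyl and benzyloxy, so C–C bond formation can occur only at the free para carbon C5, the future C6 and C6'; no stereocentre is formed.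

**Step 3**
Reactants: 3 1,1'-[2,2',3,3'-tetrakis(benzyloxy)-4,4'-dihydroxybiphenyl-5,5'-diyl]diethanone; 4 4-(benzyloxy)benzaldehyde (2.4 equiv)
Product: 5 (2E,2'E)-1,1'-[2,2',3,3'-tetrakis(benzyloxy)-4,4'-dihydroxybiphenyl-5,5'-diyl]bis{3-[4-(benzyloxy)phenyl]prop-2-en-1-one}
Conditions: KOH, EtOH–THF, rt, 36 h; cold dilute HCl quench
Reagents that add atoms: none
Why: Two-fold Claisen–Schmidt condensation whose E1cB dehydration gives the thermodynamic E-enones, while the phenolate form holds the open chalcone against closure to the flavanone.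

**Step 4 (key step)**
Reactants: 5 (2E,2'E)-bis(2'-hydroxychalcone)
Product: 7 (2S,2'S)-7,7',8,8'-tetrakis(benzyloxy)-2,2'-bis[4-(benzyloxy)phenyl]-2H,2'H-6,6'-bichromene, via bis(allylic alcohol) 6 (not isolated)
Conditions: NaBH4, THF–i-PrOH, 0 °C; aq. NaHCO3 work-up into toluene, dried over K2CO3; then the appropriate enantiomer of 3,3'-bis(2,4,6-triisopropylphenyl)-1,1'-binaphthalene-2,2'-diyl N-(trifluoromethylsulfonyl)phosphoramidate (10 mol %), 4 Å MS, toluene, 0.01 M, −78 °C, dark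
Reagents that add atoms: none
Why: Proposed new method: 1,2-reduction gives the doubly activated alcohol 6, which the strong chiral acid ionises at −78 °C to a 1,3-diarylallyl cation (a protonated vinyl ortho-quinone methide) held in a contact ion pair with the chiral phosphoramidate, so the phenol oxygen closes on one face of C2 in both halves, forming two pyran rings and both C2 centres while statistical amplification drains the minor sense into the separable meso 2R,2'S isomer; the closest known chemistry is the N-triflylphosphoramide-catalysed asymmetric intramolecular allylic etherification of 2-(3-hydroxyalk-1-enyl)phenols to 2H-chromenes, together with the classical borohydride–acid conversion of 2'-hydroxychalcones into flav-3-enes.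

**Step 5**
Reactants: 7 (2S,2'S)-bis(flav-3-ene)
Product: 11 (2R,2'R,3R,3'R,4R,4'S)-7,7',8,8'-tetrakis(benzyloxy)-2,2'-bis[4-(benzyloxy)phenyl]-6,6'-bichromane-3,3',4,4'-tetrol, via bis(bromohydrin) 8 (not isolated), via bis(epoxide) 9 (not isolated), via di-trans tetrol 10 (not isolated)
Conditions: NBS (2.1 equiv), DME–H2O 5:1, 0 °C, dark; K2CO3 (2.5 equiv), rt; extractive work-up; TsOH·H2O (5 mol %), THF–H2O 9:1, rt; chromatography on Et3N-washed silica
Reagents that add atoms: water, O (all four new oxygen atoms); N-bromosuccinimide, O=C1CCC(=O)N1Br (bromine only in 8, lost again in 9)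
Why: Halohydrin formation places bromine on the alkene face anti to the 2-aryl group and water at benzylic C4, intramolecular SN2 closure then puts the oxirane syn to the aryl group so that the retained C3–O bond is 2,3-cis (3R), solvolysis at C4 through the 7-alkoxy-stabilised cation gives mainly the 3,4-trans diol 10, and acid-catalysed SN1 epimerisation of the C4 carbinols equilibrates the C4 isomers, from which the unsymmetrical 4R,4'S isomer, favoured by its statistical factor of two, is separated.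

**Step 6**
Reactants: 11 (2R,2'R,3R,3'R,4R,4'S)-hexabenzyl tetrol
Product: 12 (2R,2'R,3R,3'R,4R,4'S)-2,2'-bis(4-hydroxyphenyl)-6,6'-bichromane-3,3',4,4',7,7',8,8'-octol (CNP0121763.1)
Conditions: H2 (1 atm), Pd/C (10 wt %), THF–H2O 9:1, rt; filter; Sephadex LH-20, acetone–H2O
Reagents that add atoms: none
Why: Catalytic hydrogenolysis cleaves the six aryl benzyl ethers faster than the secondary C4 carbinols or the C2–O1 bond, and the neutral, alcohol-free medium prevents ionisation or etherification at C4, so no stereocentre is touched.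

**Compound list**
1 | 1-(2,3,4-trihydroxyphenyl)ethanone | CC(=O)c1ccc(O)c(O)c1O | starting material
2 | 1-[3,4-bis(benzyloxy)-2-hydroxyphenyl]ethanone | CC(=O)c1ccc(OCc2ccccc2)c(OCc2ccccc2)c1O | intermediate
3 | 1,1'-[2,2',3,3'-tetrakis(benzyloxy)-4,4'-dihydroxybiphenyl-5,5'-diyl]diethanone | CC(=O)c1cc(-c2cc(C(C)=O)c(O)c(OCc3ccccc3)c2OCc2ccccc2)c(OCc2ccccc2)c(OCc2ccccc2)c1O | intermediate
4 | 4-(benzyloxy)benzaldehyde | O=Cc1ccc(OCc2ccccc2)cc1 | starting material
5 | (2E,2'E)-bis(2'-hydroxychalcone) of 3 and 4 | O=C(/C=C/c1ccc(OCc2ccccc2)cc1)c1cc(-c2cc(C(=O)/C=C/c3ccc(OCc4ccccc4)cc3)c(O)c(OCc3ccccc3)c2OCc2ccccc2)c(OCc2ccccc2)c(OCc2ccccc2)c1O | intermediate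
6 | (E,E)-bis(allylic alcohol) from 5, carbinol centres unselective | OC(/C=C/c1ccc(OCc2ccccc2)cc1)c1cc(-c2cc(C(O)/C=C/c3ccc(OCc4ccccc4)cc3)c(O)c(OCc3ccccc3)c2OCc2ccccc2)c(OCc2ccccc2)c(OCc2ccccc2)c1O | intermediate
7 | (2S,2'S)-7,7',8,8'-tetrakis(benzyloxy)-2,2'-bis[4-(benzyloxy)phenyl]-2H,2'H-6,6'-bichromene | c1ccccc1COc1ccc([C@H]2Oc3c(cc(-c4cc5c(c(OCc6ccccc6)c4OCc4ccccc4)O[C@H](c4ccc(OCc6ccccc6)cc4)C=C5)c(OCc4ccccc4)c3OCc3ccccc3)C=C2)cc1 | intermediate
8 | (2R,2'R,3S,3'S,4R,4'R)-3,3'-dibromo hexabenzyl 6,6'-bichromane-4,4'-diol (Br trans to aryl and to OH) | c1ccccc1COc1ccc([C@H]2Oc3c(cc(-c4cc5c(c(OCc6ccccc6)c4OCc4ccccc4)O[C@H](c4ccc(OCc6ccccc6)cc4)[C@@H](Br)[C@@H]5O)c(OCc4ccccc4)c3OCc3ccccc3)[C@@H](O)[C@@H]2Br)cc1 | intermediate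
9 | (2R,2'R,3R,3'R,4R,4'R)-3,4:3',4'-diepoxy hexabenzyl 6,6'-bichromane (each oxirane cis to its 2-aryl group) | c1ccccc1COc1ccc([C@H]2Oc3c(cc(-c4cc5c(c(OCc6ccccc6)c4OCc4ccccc4)O[C@H](c4ccc(OCc6ccccc6)cc4)[C@@H]8O[C@H]58)c(OCc4ccccc4)c3OCc3ccccc3)[C@H]7O[C@@H]27)cc1 | intermediate
10 | (2R,2'R,3R,3'R,4S,4'S)-hexabenzyl 6,6'-bichromane-3,3',4,4'-tetrol (both halves 2,3-cis-3,4-trans) | c1ccccc1COc1ccc([C@H]2Oc3c(cc(-c4cc5c(c(OCc6ccccc6)c4OCc4ccccc4)O[C@H](c4ccc(OCc6ccccc6)cc4)[C@H](O)[C@H]5O)c(OCc4ccccc4)c3OCc3ccccc3)[C@H](O)[C@H]2O)cc1 | intermediate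
11 | (2R,2'R,3R,3'R,4R,4'S)-hexabenzyl 6,6'-bichromane-3,3',4,4'-tetrol (one half all-cis, one half 3,4-trans) | c1ccccc1COc1ccc([C@H]2Oc3c(cc(-c4cc5c(c(OCc6ccccc6)c4OCc4ccccc4)O[C@H](c4ccc(OCc6ccccc6)cc4)[C@H](O)[C@H]5O)c(OCc4ccccc4)c3OCc3ccccc3)[C@@H](O)[C@H]2O)cc1 | intermediate
12 | (2R,2'R,3R,3'R,4R,4'S)-2,2'-bis(4-hydroxyphenyl)-6,6'-bichromane-3,3',4,4',7,7',8,8'-octol | Oc1ccc([C@H]2Oc3c(cc(-c4cc5c(c(O)c4O)O[C@H](c4ccc(O)cc4)[C@H](O)[C@H]5O)c(O)c3O)[C@@H](O)[C@H]2O)cc1 | target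

**Total steps:** 6. **Longest linear sequence:** 6 (1 → 2 → 3 → 5 → 7 → 11 → 12).

**Three steps most likely to fail**

Step 4. Compound 6 may cyclise racemically during work-up, and the enantioselectivity for a secondary diarylallyl cation is untested.
- The fallback sets out from 3 and comes back at 7. It sets C2 by C–C bond formation instead of C–O bond formation.
- Compound 3 is heated with N,N-dimethylformamide dimethyl acetal in toluene to give the bis(enaminone) (2E,2'E)-1,1'-[2,2',3,3'-tetrakis(benzyloxy)-4,4'-dihydroxybiphenyl-5,5'-diyl]bis[3-(dimethylamino)prop-2-en-1-one] F1.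
- HCl in CH2Cl2 then closes both pyran rings in one operation to the bis(chromone) 7,7',8,8'-tetrakis(benzyloxy)-4H,4'H-6,6'-bichromene-4,4'-dione F2.
- Asymmetric conjugate addition of 4-(benzyloxy)phenylboronic acid gives the bis(flavanone) (2S,2'S)-7,7',8,8'-tetrakis(benzyloxy)-2,2'-bis[4-(benzyloxy)phenyl]-6,6'-bichromane-4,4'-dione F3. The conditions are Pd(OCOCF3)2, the enantiomer of 4-tert-butyl-2-(pyridin-2-yl)-4,5-dihydrooxazole that delivers 2S, NH4PF6 and H2O in ClCH2CH2Cl at 60 °C.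
- NaBH4 gives the 2,4-cis bis(flavan-4-ol) (2S,2'S,4S,4'S)-7,7',8,8'-tetrakis(benzyloxy)-2,2'-bis[4-(benzyloxy)phenyl]-6,6'-bichromane-4,4'-diol F4.
- Catalytic pyridinium p-toluenesulfonate in warm toluene dehydrates F4 to 7.

Step 5. NBS may attack the aromatic rings, the epoxide may rearrange to the flavan-3-one by hydride shift, and the position of the C4 equilibrium is not known. Recovered C2-symmetric C4 isomers go back into the acid equilibration.
- The fallback sets out from 7 and comes back at 10. It sets C3 by ketone reduction and C4 by benzylic C–H oxidation.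
- Hydroboration–oxidation (BH3·THF, then NaOH/H2O2) gives the 2,3-trans bis(flavan-3-ol) (2R,2'R,3S,3'S)-7,7',8,8'-tetrakis(benzyloxy)-2,2'-bis[4-(benzyloxy)phenyl]-6,6'-bichromane-3,3'-diol F5.
- Dess–Martin periodinane gives the bis(flavan-3-one) (2R,2'R)-7,7',8,8'-tetrakis(benzyloxy)-2,2'-bis[4-(benzyloxy)phenyl]-6,6'-bichromane-3,3'-dione F6.
- LiBH(s-Bu)3 at −78 °C attacks anti to the aryl group and gives the 2,3-cis bis(flavan-3-ol) (2R,2'R,3R,3'R)-7,7',8,8'-tetrakis(benzyloxy)-2,2'-bis[4-(benzyloxy)phenyl]-6,6'-bichromane-3,3'-diol F7.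
- DDQ in CH2Cl2–H2O oxidises both C4–H positions to the cation, which water traps anti to the 3-OH to give 10. Compound 10 then enters the TsOH equilibration of step 5.

Step 2. Risks are over-oxidation to the diphenoquinone, attack on the benzylic CH2 groups, and sluggish oxidation of the chelated phenol.
- The fallback sets out from 2 and comes back at 3. It replaces radical coupling by halogenation and cross-coupling.
- N-Iodosuccinimide with catalytic CF3CO2H in MeCN iodinates para to the free OH and gives 1-[3,4-bis(benzyloxy)-2-hydroxy-5-iodophenyl]ethanone F8.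
- Bis(pinacolato)diboron (0.55 equiv), PdCl2(dppf) and K2CO3 in dioxane–H2O at 90 °C convert half of F8 into 1-[3,4-bis(benzyloxy)-2-hydroxy-5-(4,4,5,5-tetramethyl-1,3,2-dioxaborolan-2-yl)phenyl]ethanone F9.
- F9 couples in the same flask with the remaining F8 (Suzuki–Miyaura) to give 3.

**Further compounds**
F1 | step 4 | (2E,2'E)-1,1'-[2,2',3,3'-tetrakis(benzyloxy)-4,4'-dihydroxybiphenyl-5,5'-diyl]bis[3-(dimethylamino)prop-2-en-1-one] | CN(C)/C=C/C(=O)c1cc(-c2cc(C(=O)/C=C/N(C)C)c(O)c(OCc3ccccc3)c2OCc2ccccc2)c(OCc2ccccc2)c(OCc2ccccc2)c1O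
F2 | step 4 | 7,7',8,8'-tetrakis(benzyloxy)-4H,4'H-6,6'-bichromene-4,4'-dione | O=c1ccoc2c(OCc3ccccc3)c(OCc3ccccc3)c(-c3cc4c(=O)ccoc4c(OCc4ccccc4)c3OCc3ccccc3)cc12
F3 | step 4 | (2S,2'S)-7,7',8,8'-tetrakis(benzyloxy)-2,2'-bis[4-(benzyloxy)phenyl]-6,6'-bichromane-4,4'-dione | c1ccccc1COc1ccc([C@H]2Oc3c(cc(-c4cc5c(c(OCc6ccccc6)c4OCc4ccccc4)O[C@H](c4ccc(OCc6ccccc6)cc4)CC5=O)c(OCc4ccccc4)c3OCc3ccccc3)C(=O)C2)cc1
F4 | step 4 | (2S,2'S,4S,4'S)-7,7',8,8'-tetrakis(benzyloxy)-2,2'-bis[4-(benzyloxy)phenyl]-6,6'-bichromane-4,4'-diol | c1ccccc1COc1ccc([C@H]2Oc3c(cc(-c4cc5c(c(OCc6ccccc6)c4OCc4ccccc4)O[C@H](c4ccc(OCc6ccccc6)cc4)C[C@@H]5O)c(OCc4ccccc4)c3OCc3ccccc3)[C@@H](O)C2)cc1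
F5 | step 5 | (2R,2'R,3S,3'S)-7,7',8,8'-tetrakis(benzyloxy)-2,2'-bis[4-(benzyloxy)phenyl]-6,6'-bichromane-3,3'-diol | c1ccccc1COc1ccc([C@H]2Oc3c(cc(-c4cc5c(c(OCc6ccccc6)c4OCc4ccccc4)O[C@H](c4ccc(OCc6ccccc6)cc4)[C@@H](O)C5)c(OCc4ccccc4)c3OCc3ccccc3)C[C@@H]2O)cc1
F6 | step 5 | (2R,2'R)-7,7',8,8'-tetrakis(benzyloxy)-2,2'-bis[4-(benzyloxy)phenyl]-6,6'-bichromane-3,3'-dione | c1ccccc1COc1ccc([C@H]2Oc3c(cc(-c4cc5c(c(OCc6ccccc6)c4OCc4ccccc4)O[C@H](c4ccc(OCc6ccccc6)cc4)C(=O)C5)c(OCc4ccccc4)c3OCc3ccccc3)CC2=O)cc1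
F7 | step 5 | (2R,2'R,3R,3'R)-7,7',8,8'-tetrakis(benzyloxy)-2,2'-bis[4-(benzyloxy)phenyl]-6,6'-bichromane-3,3'-diol | c1ccccc1COc1ccc([C@H]2Oc3c(cc(-c4cc5c(c(OCc6ccccc6)c4OCc4ccccc4)O[C@H](c4ccc(OCc6ccccc6)cc4)[C@H](O)C5)c(OCc4ccccc4)c3OCc3ccccc3)C[C@H]2O)cc1
F8 | step 2 | 1-[3,4-bis(benzyloxy)-2-hydroxy-5-iodophenyl]ethanone | CC(=O)c1cc(I)c(OCc2ccccc2)c(OCc2ccccc2)c1O
F9 | step 2 | 1-[3,4-bis(benzyloxy)-2-hydroxy-5-(4,4,5,5-tetramethyl-1,3,2-dioxaborolan-2-yl)phenyl]ethanone | CC(=O)c1cc(B2OC(C)(C)C(C)(C)O2)c(OCc2ccccc2)c(OCc2ccccc2)c1O
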